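Remark on the chemistry: the target has no stereocentre and no stereogenic double bond, so its SMILES is complete without descriptors. The single stereocentre that arises on the way (C3 of compound 10) is formed as a racemate and is removed again in step 6.

## Analysis of the target

Target 13 is an isoflavone: ring A is fused to the pyranone ring C (O1, C2, C3, C4, C4a, C8a), and ring B (C1' to C6') sits on C3. The oxygen pattern is 5-OH, 7-O-prenyl, 2'-OH and 4'-OH, which makes 13 the 7-O-prenyl ether of 2'-hydroxygenistein. Nothing stereochemical has to be set, because the prenyl alkene ends in two methyl groups and every ring carbon of the chromenone is trigonal. The sensitive groups are the aryl prenyl ether (ionisation by acid, hydrogenation, thermal Claisen shift, attack by bromine or peracids), the electron-rich resorcinol ring B, and C2 of the pyranone, which accepts nucleophiles under strongly basic conditions. The difficulty lies in telling four phenolic oxygens apart, since only O7 is alkylated, and in building ring C with the aryl group on C3 under conditions the prenyl ether survives. The strategy rests on the adjacency of C3 and C4: once C3 carries a hydroxyl group, the pair is an α-hydroxy ketone whose two carbons are both former carbonyl carbons. C4 then traces back to a formyl group on C4a, and C3 to the ring B aryl ketone whose CH2 group (C2) hangs on O1. Because C4a is para to C7, the formyl group of the symmetrical trihydroxybenzaldehyde 1 singles out the C7 oxygen for prenylation and leaves two equivalent ortho hydroxyls, one for O1 and one for the 5-OH, so ring A needs no protecting group.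

## Retrosynthetic reasoning

**13 from 12 (O–Si bonds at O2' and O4').** The last operation is removal of two silyl groups from the protected isoflavone 12. Ring B has to be masked because its free phenols would compete in the ether-forming steps, and a free 2'-oxygen would close onto the bromomethyl ketone carbon. Silyl ethers are chosen because a fluoride source leaves the prenyl ether untouched, whereas acid-labile or hydrogenolysable groups would not.

**12 from 10 (C2=C3 double bond).** Formal addition of water across C2=C3 gives the tertiary alcohol 10, a 3-hydroxyisoflavanone. This turns C3 into a carbinol carbon next to the C4 ketone and so exposes the α-hydroxy ketone. In the forward direction the dehydration has only one regiochemical outcome: C4 is a carbonyl carbon and the aryl ipso carbon has no hydrogen, so only C2 can deliver the proton. It runs through the activated ester 11.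

**10 from 9 (C3–C4 bond).** The α-hydroxy ketone is cut between its two oxygenated carbons. This is the only ring C bond whose cleavage gives two carbonyl groups, a formyl group on ring A and the aryl ketone of ring B, held together in 9 by the O1–C2 ether. Since both carbons are electrophiles in 9, the forward reaction must reverse the polarity of the aldehyde carbon, and a thiazolium-derived carbene does this catalytically. It also has to outrun the normal-polarity aldol reaction of the ketone CH2 group with the aldehyde.

**9 from 3 and 8 (O1–C2 ether bond).** Cutting the aryl ether gives the dihydroxy aldehyde 3 and the bromomethyl ketone 8. The two ortho hydroxyls of 3 are equivalent, so there is no regiochemical question. After the first alkylation the remaining hydroxyl is locked in a hydrogen bond to the formyl group, which should stop the reaction at the mono-ether.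

**3 from 1 and 2 (O7–CH2 bond).** The prenyl group is put on first, from prenyl bromide 2. In 1 the para hydroxyl is the most acidic and the only one not chelated to the formyl group, so acidity alone directs the alkylation to the future O7.

**8 from 6 through 7, and 6 from 4 and 5 (C–Br and O–Si bonds).** The bromide of 8 is introduced on the methyl ketone 6 by way of its silyl enol ether 7, so that electrophilic bromine meets the enol ether and not the activated ring, and no acid is set free. Ketone 6 is the bis-silyl ether of the purchasable dihydroxyacetophenone 4, made with the silyl chloride 5.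

## Alternatives that were turned down

**Alternative 1:** Ring C from an aryne and a β-methoxyacrylic acid.
- Disconnection: O1–C8a, C4–C4a and O1–C2 are cut together. Ring A comes from 3,5-dimethoxy-2-(trimethylsilyl)phenyl trifluoromethanesulfonate A1, and C2, C3, C4 and ring B from 2-(2,4-dimethoxyphenyl)-3-methoxyacrylic acid A2.
- Forward key step: fluoride releases the aryne from A1. The carboxylate of A2 adds at the aryne carbon remote from the flanking methoxy group, and the aryl anion formed next to that methoxy group takes over the acyl group. The phenoxide set free then closes ring C by addition–elimination at the methoxy-bearing alkene carbon, giving 3-(2,4-dimethoxyphenyl)-5,7-dimethoxy-4H-chromen-4-one A3.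
- For it: three bonds and the whole of ring C form in one convergent operation. The known directing effect of an alkoxy group next to an aryne places the carbonyl correctly between C5 and the ring oxygen, and no oxidation-state adjustment follows.
- Against it: all four oxygens arrive as methyl ethers. Fluoride is the trigger, so the fluoride-labile silyl groups that suit a prenyl ether cannot be used on ring B. The Lewis-acidic cleavage needed for three non-chelated methyl ethers would not spare a prenyl ether, so the prenyl group has to be added last to the tetraphenol 3-(2,4-dihydroxyphenyl)-5,7-dihydroxy-4H-chromen-4-one A4. There O7 is the most acidic site, but three further phenols and two electron-rich rings invite over-alkylation and C-prenylation. A1 also needs several steps from a phloroglucinol ether, which puts the route at about nine to ten steps.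
- Comparison: this alternative is stronger in bonds formed per step and in convergence. The chosen strategy forms only one carbon–carbon bond in its key step, but it carries the final oxygen pattern (prenyl on O7, free 5-OH, fluoride-labile groups on ring B) from two-step fragment syntheses and finishes in two mild steps.

**Alternative 2:** Quinoketene hetero-Diels–Alder reaction with a β-methoxystyrene.
- Disconnection: C3–C4 and O1–C2 are cut. Ring A and C4 come from 5-hydroxy-2,2-dimethyl-7-[(3-methylbut-2-en-1-yl)oxy]-4H-1,3-benzodioxin-4-one A5, and C2, C3 and ring B from 1-(2-methoxyethenyl)-2,4-bis(triisopropylsilyloxy)benzene A6.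
- Forward key step: irradiation near 300 nm makes A5 lose its acetonide carbonyl component and gives an ortho-quinone ketene. The aryl-bearing carbon of the enol ether A6 bonds to the ketene carbon and the ring oxygen to the methoxy-bearing carbon. The product is 5-hydroxy-2-methoxy-7-[(3-methylbut-2-en-1-yl)oxy]-3-[2,4-bis(triisopropylsilyloxy)phenyl]chroman-4-one A7, a mixture of racemic diastereomers, and loss of its C2 methoxy group as the alcohol would lead straight to compound 12.
- For it: two bonds and ring C form in one step. The polarity of the enol ether fixes the aryl group on C3. The protecting-group pattern is the same as in the chosen route, and the elimination from an acetal carbon is easier than the dehydration of a tertiary alcohol. On these points it is as strong or stronger, and the step count is about the same (about seven).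
- Against it: the excited-state step must be selective in a system with three light-absorbing units. The chelated hydroxy-carbonyl unit of A5 can lose its excitation by internal proton transfer. The aryl prenyl ether can undergo a photochemical oxygen-to-carbon allyl shift. The electron-rich styrene A6 absorbs in the same window and can isomerise or dimerise. Quinone ketenes are normally intercepted by oxygen or nitrogen nucleophiles, so capture by a carbon–carbon double bond in the [4+2] sense has to compete with ketene dimerisation and with [2+2] addition.
- Comparison: the chosen strategy gives away one bond per key step, but its ring closure is a ground-state, catalytic reaction of a type established for O-(2-oxoalkyl) salicylaldehydes, and none of its steps needs light.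

**Alternative 3:** Danheiser benzannulation that builds ring B on a preformed chromone.
- Disconnection: C1'–C2', C2'–C3' and C4'–C5' are cut, leaving (E)-1-diazo-4-(5,7-dimethoxy-4-oxo-4H-chromen-3-yl)but-3-en-2-one A8 and ethoxyethyne A9.
- Forward key step: photochemical Wolff rearrangement of A8 gives a vinylketene, which adds A9 across the ketene double bond. Ring opening of the cyclobutenone and six-electron electrocyclisation on warming give 3-(4-ethoxy-2-hydroxyphenyl)-5,7-dimethoxy-4H-chromen-4-one A10.
- For it: the resorcinol pattern forms regiospecifically, with the 2'-OH free and O4' already differentiated, and the C3–aryl bond is never an issue.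
- Against it: ring B is the part of the target that can simply be bought with both oxygens in place, so building it from acyclic pieces spends the key step where no problem exists. A8 needs a multi-step synthesis from a 3-formylchromone. A ketene generated under irradiation would not tolerate the prenyl alkene, so ring A must again travel as methyl ethers. The end game then needs cleavage of one ethyl and two methyl ethers followed by selective prenylation of O7, as in Alternative 1, and the step count would be the highest of all.
- Comparison: its one real strength, telling O2' from O4', is not needed here because both end as free hydroxyls. The chosen strategy places its key step on ring C, where the real construction problem lies, and reaches the target in seven steps.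

Key step: step 5

## Route

**Step 1**
Reactants: 1 2,4,6-trihydroxybenzaldehyde; 2 prenyl bromide (1-bromo-3-methylbut-2-ene)
Product: 3 2,6-dihydroxy-4-[(3-methylbut-2-en-1-yl)oxy]benzaldehyde
Conditions: K2CO3 (1.0 equiv), 2 (1.0 equiv), acetone, 0 °C to rt
Reagents that add atoms: none
Why: Williamson ether synthesis; the 4-OH is para to the formyl group and not hydrogen-bonded to it, so it is the most acidic and most accessible phenol and one equivalent of base and of 2 should alkylate it first, leaving the two chelated ortho hydroxyls.

**Step 2**
Reactants: 4 2',4'-dihydroxyacetophenone; 5 triisopropylsilyl chloride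
Product: 6 1-[2,4-bis(triisopropylsilyloxy)phenyl]ethan-1-one
Conditions: 5 (2.5 equiv), imidazole, DMAP (cat.), DMF, rt to 50 °C
Reagents that add atoms: none
Why: Silylation of phenols; the 4'-OH reacts quickly and the chelated 2'-OH more slowly, hence the excess of 5 and the warming. Aryl triisopropylsilyl ethers should tolerate the carbonate, amine and carbene conditions that follow and leave with fluoride.

**Step 3**
Reactants: 6 1-[2,4-bis(triisopropylsilyloxy)phenyl]ethan-1-one
Product: 8 2-bromo-1-[2,4-bis(triisopropylsilyloxy)phenyl]ethan-1-one, via trimethylsilyl enol ether 7 (not isolated)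
Conditions: TMSOTf, Et3N, CH2Cl2, 0 °C; then NBS, 0 °C; aq. NaHCO3
Reagents that add atoms: N-bromosuccinimide, O=C1CCC(=O)N1Br (Br of 8); trimethylsilyl trifluoromethanesulfonate, C[Si](C)(C)OS(=O)(=O)C(F)(F)F (SiMe3 of 7 only)
Why: Soft enolisation to the silyl enol ether, then electrophilic bromination of the enol ether; the enol ether is far more nucleophilic than the silyloxy-substituted ring and no HBr is formed, so bromine should go to the side chain and the aryl silyl ethers should stay intact.

**Step 4**
Reactants: 3 2,6-dihydroxy-4-[(3-methylbut-2-en-1-yl)oxy]benzaldehyde; 8 2-bromo-1-[2,4-bis(triisopropylsilyloxy)phenyl]ethan-1-one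
Product: 9 2-hydroxy-4-[(3-methylbut-2-en-1-yl)oxy]-6-{2-oxo-2-[2,4-bis(triisopropylsilyloxy)phenyl]ethoxy}benzaldehyde
Conditions: K2CO3 (1.1 equiv), 8 (1.0 equiv, added slowly), acetone, rt
Reagents that add atoms: none
Why: Williamson ether synthesis by SN2 displacement on an activated α-bromo ketone; the two ortho hydroxyls of 3 are equivalent, and after the first alkylation the remaining one is held in a hydrogen bond to the formyl group, which should stop the reaction at the mono-ether. Room temperature and a weak base should keep the ketone arm from aldol condensation onto the deactivated aldehyde.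

**Step 5**
Reactants: 9 2-hydroxy-4-[(3-methylbut-2-en-1-yl)oxy]-6-{2-oxo-2-[2,4-bis(triisopropylsilyloxy)phenyl]ethoxy}benzaldehyde
Product: 10 racemic 3,5-dihydroxy-7-[(3-methylbut-2-en-1-yl)oxy]-3-[2,4-bis(triisopropylsilyloxy)phenyl]chroman-4-one
Conditions: 3-benzyl-5-(2-hydroxyethyl)-4-methylthiazolium chloride (20 mol%), Et3N (50 mol%), degassed 1,4-dioxane, 60 °C, argon
Reagents that add atoms: none
Why: Et3N deprotonates the thiazolium salt at its C2 and the carbene adds to the formyl group, which the hydrogen bond from the neighbouring 2-OH keeps electrophilic despite three donor oxygens; proton transfer gives the enaminol (Breslow intermediate), an acyl anion equivalent at the future C4. This carbon attacks the tethered aryl ketone carbon (future C3) and closes ring C in a 6-exo-trig mode; proton transfer and loss of the carbene release the α-hydroxy ketone and return the catalyst. The closest known reaction type is the carbene-catalysed intramolecular crossed aldehyde–ketone benzoin reaction of 2-(2-oxoalkoxy)benzaldehydes to 3-hydroxychroman-4-ones. The new stereocentre C3 is under no control with an achiral catalyst, so 10 should form as the racemate, which is acceptable because step 6 makes C3 trigonal. The selectivity needed is chemoselectivity: carbene-mediated C3–C4 bond formation must outrun the amine-mediated aldol condensation of the CH2 group onto the aldehyde, which would close a benzofuran, and intermolecular homo-benzoin coupling. The substrate helps on each count: only the aldehyde can form the acyl anion equivalent, the tether makes the addition intramolecular, the twisted ortho-silyloxyaryl ketone is poorly conjugated and so a fair electrophile, and the two ortho substituents of the aldehyde disfavour bimolecular coupling. A sub-stoichiometric weak amine in an aprotic solvent keeps enolate chemistry slow, degassing protects the enaminol from oxidation, and the new hydrogen bond between the 5-OH and the C4 carbonyl should hold the product against the retro-benzoin reaction.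

**Step 6**
Reactants: 10 racemic 3,5-dihydroxy-7-[(3-methylbut-2-en-1-yl)oxy]-3-[2,4-bis(triisopropylsilyloxy)phenyl]chroman-4-one
Product: 12 5-hydroxy-7-[(3-methylbut-2-en-1-yl)oxy]-3-[2,4-bis(triisopropylsilyloxy)phenyl]-4H-chromen-4-one, via tertiary chlorosulfite 11 (not isolated)
Conditions: SOCl2 (1.5 equiv), pyridine (5 equiv), CH2Cl2, 0 °C to rt; aq. NaHCO3
Reagents that add atoms: thionyl chloride, O=S(Cl)Cl (S(=O)Cl of 11 only; no atoms remain in 12)
Why: Dehydration of a tertiary alcohol through its chlorosulfite; only C2 carries β-hydrogens, so pyridine-assisted loss of SO2 and chloride can only give the C2=C3 double bond, which is driven by formation of the conjugated pyranone and removes the stereocentre. Excess pyridine buffers HCl, so the prenyl ether and silyl ethers should survive, and any sulfinylation of the chelated 5-OH is reversed on aqueous work-up.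

**Step 7**
Reactants: 12 5-hydroxy-7-[(3-methylbut-2-en-1-yl)oxy]-3-[2,4-bis(triisopropylsilyloxy)phenyl]-4H-chromen-4-one
Product: 13 3-(2,4-dihydroxyphenyl)-5-hydroxy-7-[(3-methylbut-2-en-1-yl)oxy]-4H-chromen-4-one
Conditions: Bu4NF (2.5 equiv), AcOH (2.5 equiv), THF, 0 °C to rt
Reagents that add atoms: none
Why: Fluoride-mediated cleavage of aryl silyl ethers, driven by the strong Si–F bond; buffering with AcOH keeps the medium near neutral so that C2 of the pyranone is not attacked, and the prenyl ether is inert to fluoride.

## Compound list

1 | 2,4,6-trihydroxybenzaldehyde | O=Cc1c(O)cc(O)cc1O | starting material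
2 | prenyl bromide (1-bromo-3-methylbut-2-ene) | CC(C)=CCBr | starting material
3 | 2,6-dihydroxy-4-[(3-methylbut-2-en-1-yl)oxy]benzaldehyde | CC(C)=CCOc1cc(O)c(C=O)c(O)c1 | intermediate
4 | 2',4'-dihydroxyacetophenone | CC(=O)c1ccc(O)cc1O | starting material
5 | triisopropylsilyl chloride | CC(C)[Si](Cl)(C(C)C)C(C)C | starting material
6 | 1-[2,4-bis(triisopropylsilyloxy)phenyl]ethan-1-one | CC(=O)c1ccc(O[Si](C(C)C)(C(C)C)C(C)C)cc1O[Si](C(C)C)(C(C)C)C(C)C | intermediate
7 | trimethyl({1-[2,4-bis(triisopropylsilyloxy)phenyl]ethenyl}oxy)silane | C=C(O[Si](C)(C)C)c1ccc(O[Si](C(C)C)(C(C)C)C(C)C)cc1O[Si](C(C)C)(C(C)C)C(C)C | intermediate (not isolated)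
8 | 2-bromo-1-[2,4-bis(triisopropylsilyloxy)phenyl]ethan-1-one | BrCC(=O)c1ccc(O[Si](C(C)C)(C(C)C)C(C)C)cc1O[Si](C(C)C)(C(C)C)C(C)C | intermediate
9 | 2-hydroxy-4-[(3-methylbut-2-en-1-yl)oxy]-6-{2-oxo-2-[2,4-bis(triisopropylsilyloxy)phenyl]ethoxy}benzaldehyde | CC(C)=CCOc1cc(O)c(C=O)c(OCC(=O)c2ccc(O[Si](C(C)C)(C(C)C)C(C)C)cc2O[Si](C(C)C)(C(C)C)C(C)C)c1 | intermediate
10 | 3,5-dihydroxy-7-[(3-methylbut-2-en-1-yl)oxy]-3-[2,4-bis(triisopropylsilyloxy)phenyl]chroman-4-one, racemate | CC(C)=CCOc1cc(O)c2C(=O)C(O)(c3ccc(O[Si](C(C)C)(C(C)C)C(C)C)cc3O[Si](C(C)C)(C(C)C)C(C)C)COc2c1 | intermediate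
11 | 5-hydroxy-7-[(3-methylbut-2-en-1-yl)oxy]-4-oxo-3-[2,4-bis(triisopropylsilyloxy)phenyl]chroman-3-yl chlorosulfite, racemate | CC(C)=CCOc1cc(O)c2C(=O)C(OS(=O)Cl)(c3ccc(O[Si](C(C)C)(C(C)C)C(C)C)cc3O[Si](C(C)C)(C(C)C)C(C)C)COc2c1 | intermediate (not isolated)
12 | 5-hydroxy-7-[(3-methylbut-2-en-1-yl)oxy]-3-[2,4-bis(triisopropylsilyloxy)phenyl]-4H-chromen-4-one | CC(C)=CCOc1cc(O)c2c(=O)c(-c3ccc(O[Si](C(C)C)(C(C)C)C(C)C)cc3O[Si](C(C)C)(C(C)C)C(C)C)coc2c1 | intermediate
13 | 3-(2,4-dihydroxyphenyl)-5-hydroxy-7-[(3-methylbut-2-en-1-yl)oxy]-4H-chromen-4-one | CC(C)=CCOc1cc(O)c2c(=O)c(-c3ccc(O)cc3O)coc2c1 | target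

## Step count and least certain steps

Total step count: 7. Longest linear sequence: 6 steps (4 to 6 to 8 to 9 to 10 to 12 to 13, steps 2 to 7).

**Step 5 (key step).**
- What may go wrong: carbene addition to the aldehyde may be slow, because the aldehyde is flanked by two oxygen substituents and deactivated by the chelated, partly ionised phenol. The amine-mediated aldol closure to a benzofuran, or oxidation of the acyl anion equivalent by traces of air, could then take over. Addition to the ketone, which is shielded by the ortho silyloxy group, may also revert.
- Fallback: this sets out from 9 and removes the acidic phenol before the carbene step. Silylation of 9 (TBSCl, imidazole, DMF, rt) should give 2-(tert-butyldimethylsilyloxy)-4-[(3-methylbut-2-en-1-yl)oxy]-6-{2-oxo-2-[2,4-bis(triisopropylsilyloxy)phenyl]ethoxy}benzaldehyde F1, a fully O-substituted salicylaldehyde of exactly the kind for which the carbene-catalysed closure is established. With no acidic proton present, the same thiazolium salt or a more nucleophilic bicyclic triazolium salt with Et3N should close it to racemic 5-(tert-butyldimethylsilyloxy)-3-hydroxy-7-[(3-methylbut-2-en-1-yl)oxy]-3-[2,4-bis(triisopropylsilyloxy)phenyl]chroman-4-one F2. SOCl2 and pyridine would take F2 through racemic 5-(tert-butyldimethylsilyloxy)-7-[(3-methylbut-2-en-1-yl)oxy]-4-oxo-3-[2,4-bis(triisopropylsilyloxy)phenyl]chroman-3-yl chlorosulfite F3 to 5-(tert-butyldimethylsilyloxy)-7-[(3-methylbut-2-en-1-yl)oxy]-3-[2,4-bis(triisopropylsilyloxy)phenyl]-4H-chromen-4-one F4. Bu4NF with AcOH then removes all three silyl groups, and the sequence comes back to the route at the target 13.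

**Step 6.**
- What may go wrong: the chlorosulfite may collapse by internal return to a tertiary chloride in place of eliminating, and the 5-OH may be sulfinylated. If the base is used up, the HCl formed could ionise the prenyl ether.
- Fallback: this sets out from 10 and replaces the base-mediated anti elimination by a thermal, intramolecular syn elimination. The Burgess reagent (methyl N-(triethylammoniosulfonyl)carbamate, THF, 50 °C) should convert the tertiary alcohol into the triethylammonium salt of racemic 5-hydroxy-7-[(3-methylbut-2-en-1-yl)oxy]-4-oxo-3-[2,4-bis(triisopropylsilyloxy)phenyl]chroman-3-yl N-(methoxycarbonyl)sulfamate F5. Its sulfamate nitrogen takes the syn hydrogen from C2 without chloride or free acid, and the sequence comes back to the route at 12.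

**Step 4.**
- What may go wrong: the carbonate may take the product further by aldol condensation of the new ketone arm onto the ortho formyl group, may alkylate both hydroxyls, or may transfer a silyl group from the activated aryl silyl ethers to the phenoxide.
- Fallback: this sets out from the enol ether 7 (made from 6 as in step 3) and forms the ether bond without base. Rubottom oxidation of 7 (mCPBA, NaHCO3, CH2Cl2, 0 °C) should give 2-(trimethylsilyloxy)-1-[2,4-bis(triisopropylsilyloxy)phenyl]ethan-1-one F6, and brief treatment with citric acid in MeOH should give 2-hydroxy-1-[2,4-bis(triisopropylsilyloxy)phenyl]ethan-1-one F7. Mitsunobu etherification of F7 with the phenol 3 (PPh3, diisopropyl azodicarboxylate, THF, 0 °C) then comes back to the route at 9.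

**Step 3.**
- What may go wrong: bromine may enter the doubly activated ring in place of the side chain, a second bromine may add at the α-carbon, or the ortho silyl ether may be lost if acid builds up.
- Fallback: this sets out from 4 and reverses the order of operations, so that the halogenation is done on the acid-tolerant free phenol. Copper dibromide CuBr2 (divalent copper) in EtOAc/CHCl3 at reflux is a known side-chain-selective bromination of hydroxyacetophenones and should give 2-bromo-1-(2,4-dihydroxyphenyl)ethan-1-one F8. Silylation of both phenols with triisopropylsilyl triflate and the non-nucleophilic base 2,6-lutidine (CH2Cl2, −78 to 0 °C) then comes back to the route at 8.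

**Step 1.**
- What may go wrong: the ambident phloroglucinol-type phenoxide may be prenylated on carbon or twice on oxygen.
- Fallback: this sets out from 1 and uses a Mitsunobu etherification with 3-methylbut-2-en-1-ol (PPh3, diisopropyl azodicarboxylate, THF, 0 °C) in place of the alkyl halide. Under these neutral conditions only the most acidic, unchelated 4-OH should be engaged and no free phenoxide is present for C-alkylation; the sequence comes back to the route at 3.

## Further compounds

F1 | step 5 | 2-(tert-butyldimethylsilyloxy)-4-[(3-methylbut-2-en-1-yl)oxy]-6-{2-oxo-2-[2,4-bis(triisopropylsilyloxy)phenyl]ethoxy}benzaldehyde | CC(C)=CCOc1cc(O[Si](C)(C)C(C)(C)C)c(C=O)c(OCC(=O)c2ccc(O[Si](C(C)C)(C(C)C)C(C)C)cc2O[Si](C(C)C)(C(C)C)C(C)C)c1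
F2 | step 5 | 5-(tert-butyldimethylsilyloxy)-3-hydroxy-7-[(3-methylbut-2-en-1-yl)oxy]-3-[2,4-bis(triisopropylsilyloxy)phenyl]chroman-4-one, racemate | CC(C)=CCOc1cc(O[Si](C)(C)C(C)(C)C)c2C(=O)C(O)(c3ccc(O[Si](C(C)C)(C(C)C)C(C)C)cc3O[Si](C(C)C)(C(C)C)C(C)C)COc2c1
F3 | step 5 | 5-(tert-butyldimethylsilyloxy)-7-[(3-methylbut-2-en-1-yl)oxy]-4-oxo-3-[2,4-bis(triisopropylsilyloxy)phenyl]chroman-3-yl chlorosulfite, racemate | CC(C)=CCOc1cc(O[Si](C)(C)C(C)(C)C)c2C(=O)C(OS(=O)Cl)(c3ccc(O[Si](C(C)C)(C(C)C)C(C)C)cc3O[Si](C(C)C)(C(C)C)C(C)C)COc2c1
F4 | step 5 | 5-(tert-butyldimethylsilyloxy)-7-[(3-methylbut-2-en-1-yl)oxy]-3-[2,4-bis(triisopropylsilyloxy)phenyl]-4H-chromen-4-one | CC(C)=CCOc1cc(O[Si](C)(C)C(C)(C)C)c2c(=O)c(-c3ccc(O[Si](C(C)C)(C(C)C)C(C)C)cc3O[Si](C(C)C)(C(C)C)C(C)C)coc2c1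
F5 | step 6 | triethylammonium salt of 5-hydroxy-7-[(3-methylbut-2-en-1-yl)oxy]-4-oxo-3-[2,4-bis(triisopropylsilyloxy)phenyl]chroman-3-yl N-(methoxycarbonyl)sulfamate, racemate | CC(C)=CCOc1cc(O)c2C(=O)C(OS(=O)(=O)[N-]C(=O)OC)(c3ccc(O[Si](C(C)C)(C(C)C)C(C)C)cc3O[Si](C(C)C)(C(C)C)C(C)C)COc2c1.CC[NH+](CC)CC
F6 | step 4 | 2-(trimethylsilyloxy)-1-[2,4-bis(triisopropylsilyloxy)phenyl]ethan-1-one | C[Si](C)(C)OCC(=O)c1ccc(O[Si](C(C)C)(C(C)C)C(C)C)cc1O[Si](C(C)C)(C(C)C)C(C)C
F7 | step 4 | 2-hydroxy-1-[2,4-bis(triisopropylsilyloxy)phenyl]ethan-1-one | OCC(=O)c1ccc(O[Si](C(C)C)(C(C)C)C(C)C)cc1O[Si](C(C)C)(C(C)C)C(C)C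
F8 | step 3 | 2-bromo-1-(2,4-dihydroxyphenyl)ethan-1-one | O=C(CBr)c1ccc(O)cc1O
F0 | step 1 | none | none
A1 | alternative 1 | 3,5-dimethoxy-2-(trimethylsilyl)phenyl trifluoromethanesulfonate | COc1cc(OC)c([Si](C)(C)C)c(OS(=O)(=O)C(F)(F)F)c1
A2 | alternative 1 | 2-(2,4-dimethoxyphenyl)-3-methoxyacrylic acid | COC=C(C(=O)O)c1ccc(OC)cc1OC
A3 | alternative 1 | 3-(2,4-dimethoxyphenyl)-5,7-dimethoxy-4H-chromen-4-one | COc1ccc(-c2coc3cc(OC)cc(OC)c3c2=O)c(OC)c1
A4 | alternative 1 | 3-(2,4-dihydroxyphenyl)-5,7-dihydroxy-4H-chromen-4-one | O=c1c(-c2ccc(O)cc2O)coc2cc(O)cc(O)c12
A5 | alternative 2 | 5-hydroxy-2,2-dimethyl-7-[(3-methylbut-2-en-1-yl)oxy]-4H-1,3-benzodioxin-4-one | CC(C)=CCOc1cc(O)c2C(=O)OC(C)(C)Oc2c1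
A6 | alternative 2 | 1-(2-methoxyethenyl)-2,4-bis(triisopropylsilyloxy)benzene | COC=Cc1ccc(O[Si](C(C)C)(C(C)C)C(C)C)cc1O[Si](C(C)C)(C(C)C)C(C)C
A7 | alternative 2 | 5-hydroxy-2-methoxy-7-[(3-methylbut-2-en-1-yl)oxy]-3-[2,4-bis(triisopropylsilyloxy)phenyl]chroman-4-one, mixture of racemic diastereomers | CC(C)=CCOc1cc(O)c2C(=O)C(c3ccc(O[Si](C(C)C)(C(C)C)C(C)C)cc3O[Si](C(C)C)(C(C)C)C(C)C)C(OC)Oc2c1
A8 | alternative 3 | (E)-1-diazo-4-(5,7-dimethoxy-4-oxo-4H-chromen-3-yl)but-3-en-2-one | COc1cc(OC)c2c(c1)occ(/C=C/C(=O)C=[N+]=[N-])c2=O
A9 | alternative 3 | ethoxyethyne | CCOC#C
A10 | alternative 3 | 3-(4-ethoxy-2-hydroxyphenyl)-5,7-dimethoxy-4H-chromen-4-one | CCOc1ccc(-c2coc3cc(OC)cc(OC)c3c2=O)c(O)c1
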